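**Retrosynthetic overview**
- The butenolide is the only ring that is built, and it is built last: its C5–O1 bond comes from anti 5-exo-dig attack of a CO2-derived carboxylate on a silver-activated alkyne, which also fixes the (5Z) geometry.
- The ethyl alkynyl ketone needed for this is made in the same flask from a silyl-capped alkyne and a C3 acyl chloride.
- The (E)-C4'=C5' alkene comes from a Wittig reaction between an East allylic tributylphosphonium ylide and a West β-alkynyl aldehyde.
- The single stereocentre is set in the West aldehyde by Rh-catalysed asymmetric conjugate alkynylation of a C4 enal.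
- Both furan rings are bought intact as one 3-furylmethyl building block used twice: once as a Grignard reagent (SN2' opening of a C5 vinyl epoxide), once as the electrophile in a C5-selective borylation/Suzuki coupling.

Assumption: (R)-DTBM-SEGPHOS is taken to give the (S)-aldehyde in step 5; if the measured sense is opposite, its enantiomer is used with nothing else changed.

**Step 1**
Reactants: 1 furan-3-ylmethanol
Product: 3 3-(chloromethyl)furan, via furan-3-ylmethyl methanesulfonate 2 (not isolated)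
Conditions: MsCl, s-collidine, LiCl, DMF, 0 °C → rt
Reagents that add atoms: lithium chloride, [Li+].[Cl-]
Why: Collington–Meyers chlorination: in situ mesylation and SN2 displacement by chloride under collidine buffering, which the acid-sensitive furan tolerates; no stereocentre is involved.

**Step 2**
Reactants: 3 3-(chloromethyl)furan; 4 2-methyl-2-vinyloxirane (isoprene monoxide, racemic)
Product: 6 (2E)-5-(furan-3-yl)-2-methylpent-2-en-1-ol, via (furan-3-ylmethyl)magnesium chloride 5 (not isolated)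
Conditions: Mg, THF, 0 °C → rt; then 4, CuI (10 mol %), THF, −40 → 0 °C; aq NH4Cl
Reagents that add atoms: none
Why: Grignard formation followed by copper-catalysed SN2' opening of the vinyl epoxide gives the trisubstituted (E)-allylic alcohol preferentially (typically ≥ 9:1, minor Z isomer removed by chromatography); the epoxide stereocentre is destroyed.

**Step 3**
Reactants: 6 (2E)-5-(furan-3-yl)-2-methylpent-2-en-1-ol; 3 3-(chloromethyl)furan
Product: 8 (2E)-5-[5-(furan-3-ylmethyl)furan-3-yl]-2-methylpent-2-en-1-ol, via bis(pinacolboryl) intermediate 7 (not isolated)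
Conditions: [Ir(OMe)(cod)]2 (1.5 mol %), dtbpy (3 mol %), HBpin (2.5 equiv), THF, rt; then 3 (1.3 equiv), Pd(dppf)Cl2 (3 mol %), aq K3PO4, 60 °C
Reagents that add atoms: none
Why: One-pot Ir-catalysed C–H borylation / Suzuki–Miyaura coupling: after the OH is capped as O–Bpin, the sterically controlled Ir/dtbpy catalyst borylates the only unhindered α-C–H (C5) of the 3-alkylfuran, and the furyl boronate couples with the furylmethyl chloride under Pd while aqueous base frees the alcohol.

**Step 4**
Reactants: 8 (2E)-5-[5-(furan-3-ylmethyl)furan-3-yl]-2-methylpent-2-en-1-ol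
Product: 9 4-[(3E)-5-bromo-4-methylpent-3-en-1-yl]-2-(furan-3-ylmethyl)furan
Conditions: CBr4, PPh3, CH2Cl2, 0 °C
Reagents that add atoms: tetrabromomethane, BrC(Br)(Br)Br
Why: Appel reaction under neutral conditions substitutes the primary allylic carbon by SN2 without allylic transposition or E/Z erosion; the bromide is used at once.

**Step 5**
Reactants: 10 (2E)-but-2-enal; 11 ethynyltri(propan-2-yl)silane
Product: 12 (3S)-3-methyl-5-[tri(propan-2-yl)silyl]pent-4-ynal
Conditions: [Rh(OAc)(C2H4)2]2 (2.5 mol %), (R)-DTBM-SEGPHOS (6 mol %), 11 (1.5 equiv), MeOH, 40 °C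
Reagents that add atoms: none
Why: Rh(I)/bisphosphine-catalysed asymmetric conjugate alkynylation of an enal: the bulky silyl group suppresses alkyne dimerisation and the chiral Rh-alkynyl adds to one face of the s-trans enal, setting C3 as S.

**Step 6**
Reactants: 9 4-[(3E)-5-bromo-4-methylpent-3-en-1-yl]-2-(furan-3-ylmethyl)furan; 12 (3S)-3-methyl-5-[tri(propan-2-yl)silyl]pent-4-ynal
Product: 15 2-(furan-3-ylmethyl)-4-[(3E,5E,8S)-4,8-dimethyl-10-[tri(propan-2-yl)silyl]deca-3,5-dien-9-yn-1-yl]furan, via allylic tributylphosphonium bromide 13 (not isolated), via phosphonium ylide 14 (not isolated)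
Conditions: PBu3, THF, rt; KOtBu, −78 °C; then 12 (1.3 equiv), −78 °C → rt
Reagents that add atoms: none
Why: Wittig olefination with a semi-stabilised allylic tributylphosphonium ylide, which is E-selective for the new disubstituted alkene (typically ≥ 9:1) and keeps the trisubstituted alkene geometry; the β-stereocentre of 12 is not acidic and is untouched.

**Step 7**
Reactants: 15 2-(furan-3-ylmethyl)-4-[(3E,5E,8S)-4,8-dimethyl-10-[tri(propan-2-yl)silyl]deca-3,5-dien-9-yn-1-yl]furan
Product: 19 (5Z)-5-[(2S,4E,6E)-9-[5-(furan-3-ylmethyl)furan-3-yl]-2,6-dimethylnona-4,6-dien-1-ylidene]-4-hydroxy-3-methylfuran-2(5H)-one, via silver acetylide 16 (not isolated), via ynone 17 (not isolated), via β-keto carboxylate 18 (not isolated)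
Conditions: AgF (1.1 equiv), MeCN, rt, dark; EtCOCl (1.1 equiv), rt → 50 °C; then AgOAc (10 mol %), DBU (4 equiv), CO2 (1 MPa), rt; aq citric acid (pH 3)
Reagents that add atoms: propanoyl chloride, CCC(Cl)=O; carbon dioxide, O=C=O
Why: Proposed new method: a one-flask silver-mediated three-component annulation of an alkynylsilane, an acyl chloride and CO2, not reported as such – fluoride attack at silicon with Ag(I) on the alkyne gives silver acetylide 16, which is C-acylated by propanoyl chloride (AgCl precipitates) to ynone 17; DBU enolises the unhindered CH2 of the ethyl ketone, the enolate takes up CO2 at carbon to give β-keto carboxylate 18, and Ag(I) π-activation triggers anti 5-exo-dig attack of the carboxylate oxygen on the alkyne carbon next to the carbonyl (the key C–O bond), so that protodeargentation leaves O1 and the side chain cis, i.e. the (5Z)-ylidene, with the C2' stereocentre untouched; the closest known reactions are the silver-catalysed CO2 incorporation/cyclisation of isolated conjugated ynones to tetronic acids, the acylation of silver acetylides with acid chlorides and the AgF desilylation of bulky silylalkynes.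

**Compound list**
1 | furan-3-ylmethanol | OCc1ccoc1 | starting material
2 | furan-3-ylmethyl methanesulfonate | CS(=O)(=O)OCc1ccoc1 | intermediate
3 | 3-(chloromethyl)furan | ClCc1ccoc1 | intermediate
4 | 2-methyl-2-vinyloxirane (racemic) | CC1(C=C)CO1 | starting material
5 | (furan-3-ylmethyl)magnesium chloride | Cl[Mg]Cc1ccoc1 | intermediate
6 | (2E)-5-(furan-3-yl)-2-methylpent-2-en-1-ol | OC/C(C)=C/CCc1ccoc1 | intermediate
7 | 4,4,5,5-tetramethyl-2-{[(2E)-2-methyl-5-[5-(4,4,5,5-tetramethyl-1,3,2-dioxaborolan-2-yl)furan-3-yl]pent-2-en-1-yl]oxy}-1,3,2-dioxaborolane | CC1(C)OB(OC/C(C)=C/CCc2coc(B3OC(C)(C)C(C)(C)O3)c2)OC1(C)C | intermediate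
8 | (2E)-5-[5-(furan-3-ylmethyl)furan-3-yl]-2-methylpent-2-en-1-ol | OC/C(C)=C/CCc1coc(Cc2ccoc2)c1 | intermediate
9 | 4-[(3E)-5-bromo-4-methylpent-3-en-1-yl]-2-(furan-3-ylmethyl)furan | BrC/C(C)=C/CCc1coc(Cc2ccoc2)c1 | intermediate
10 | (2E)-but-2-enal | C/C=C/C=O | starting material
11 | ethynyltri(propan-2-yl)silane | C#C[Si](C(C)C)(C(C)C)C(C)C | starting material
12 | (3S)-3-methyl-5-[tri(propan-2-yl)silyl]pent-4-ynal | CC(C)[Si](C(C)C)(C(C)C)C#C[C@@H](C)CC=O | intermediate
13 | tributyl[(2E)-5-[5-(furan-3-ylmethyl)furan-3-yl]-2-methylpent-2-en-1-yl]phosphanium bromide | CCCC[P+](CCCC)(CCCC)C/C(C)=C/CCc1coc(Cc2ccoc2)c1.[Br-] | intermediate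
14 | tributyl[(2E)-5-[5-(furan-3-ylmethyl)furan-3-yl]-2-methylpent-2-en-1-ylidene]-λ5-phosphane (ylide) | CCCC[P+](CCCC)(CCCC)[CH-]/C(C)=C/CCc1coc(Cc2ccoc2)c1 | intermediate
15 | 2-(furan-3-ylmethyl)-4-[(3E,5E,8S)-4,8-dimethyl-10-[tri(propan-2-yl)silyl]deca-3,5-dien-9-yn-1-yl]furan | CC(C)[Si](C(C)C)(C(C)C)C#C[C@@H](C)C/C=C/C(C)=C/CCc1coc(Cc2ccoc2)c1 | intermediate
16 | {(3S,5E,7E)-10-[5-(furan-3-ylmethyl)furan-3-yl]-3,7-dimethyldeca-5,7-dien-1-yn-1-yl}silver | [Ag]C#C[C@@H](C)C/C=C/C(C)=C/CCc1coc(Cc2ccoc2)c1 | intermediate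
17 | (6S,8E,10E)-13-[5-(furan-3-ylmethyl)furan-3-yl]-6,10-dimethyltrideca-8,10-dien-4-yn-3-one | CCC(=O)C#C[C@@H](C)C/C=C/C(C)=C/CCc1coc(Cc2ccoc2)c1 | intermediate
18 | 1,8-diazabicyclo[5.4.0]undec-7-enium (6S,8E,10E)-13-[5-(furan-3-ylmethyl)furan-3-yl]-2,6,10-trimethyl-3-oxotrideca-8,10-dien-4-ynoate (C2 epimers) | CC(C(=O)[O-])C(=O)C#C[C@@H](C)C/C=C/C(C)=C/CCc1coc(Cc2ccoc2)c1.C1CCC2=[NH+]CCCN2CC1 | intermediate
19 | (5Z)-5-[(2S,4E,6E)-9-[5-(furan-3-ylmethyl)furan-3-yl]-2,6-dimethylnona-4,6-dien-1-ylidene]-4-hydroxy-3-methylfuran-2(5H)-one | CC1=C(O)/C(=C/[C@@H](C)C/C=C/C(C)=C/CCc2coc(Cc3ccoc3)c2)OC1=O | target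

**Step count**
Total: 7 steps. Longest linear sequence: 6 steps (1, 2, 3, 4, 6, 7); step 5 is the one-step side branch.

**Three steps most likely to fail**

Step 7 (the proposed new step). The risks are incomplete desilylation or acylation in MeCN, acylation of a furan, 6-endo closure to the pyranone, and base-induced loss of configuration at the propargylic stereocentre. The fallback uses only known reactions, each run and purified separately. It sets out from 15: TBAF (THF, 0 °C) gives 2-(furan-3-ylmethyl)-4-[(3E,5E,8S)-4,8-dimethyldeca-3,5-dien-9-yn-1-yl]furan F1. n-BuLi (1.0 equiv, THF, −78 °C) converts it into the lithium acetylide F2, which is acylated with N-methoxy-N-methylpropanamide (Weinreb ketone synthesis). The fallback comes back to the route at ynone 17, now isolated. Ynone 17 is then taken to 19 as a separate operation by the known silver-catalysed CO2 incorporation/5-exo-dig cyclisation of conjugated ynones (AgOAc cat., DBU, CO2 1 MPa, MeCN, rt).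

Step 3. The risks are C2 versus C5 borylation, protodeboronation of the 2-furyl boronate and borylation of 3 itself. The fallback fixes the regiochemistry by directed lithiation and builds the two-furan unit before the side chain. It sets out from 3 and 4 together with commercial furan-3-carbaldehyde and comes back at 8, bypassing 6 and 7. Furan-3-carbaldehyde is masked in situ with lithium morpholide and lithiated at C5 with s-BuLi (THF, −78 °C) to give lithium (5-lithiofuran-3-yl)(morpholin-4-yl)methanolate F3. Alkylation with 3 (CuI cat.) and hydrolytic work-up give 5-(furan-3-ylmethyl)furan-3-carbaldehyde F4. NaBH4 gives [5-(furan-3-ylmethyl)furan-3-yl]methanol F5, and MsCl/LiCl/s-collidine gives 4-(chloromethyl)-2-(furan-3-ylmethyl)furan F6. Mg in THF gives {[5-(furan-3-ylmethyl)furan-3-yl]methyl}magnesium chloride F7, which opens 4 under CuI catalysis as in step 2 to give 8.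

Step 6. The risks are a low E/Z ratio at the new alkene and enolisation of 12 by the ylide. The fallback is a Julia–Kocienski olefination with reversed polarity, which is reliably E-selective with enals. It sets out from 8 and 12 and comes back at 15, bypassing 9, 13 and 14. MnO2 (CH2Cl2) oxidises 8 to (2E)-5-[5-(furan-3-ylmethyl)furan-3-yl]-2-methylpent-2-enal F8. NaBH4 reduces 12 to (3S)-3-methyl-5-[tri(propan-2-yl)silyl]pent-4-yn-1-ol F9. Mitsunobu reaction with 1-phenyl-1H-tetrazole-5-thiol (PPh3, DIAD) gives 5-{[(3S)-3-methyl-5-[tri(propan-2-yl)silyl]pent-4-yn-1-yl]sulfanyl}-1-phenyl-1H-tetrazole F10. Oxidation with (NH4)6Mo7O24/H2O2 gives 5-{[(3S)-3-methyl-5-[tri(propan-2-yl)silyl]pent-4-yn-1-yl]sulfonyl}-1-phenyl-1H-tetrazole F11. KHMDS (DME, −60 °C) followed by F8 gives 15.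

**Further compounds**
F1 | step 7 | 2-(furan-3-ylmethyl)-4-[(3E,5E,8S)-4,8-dimethyldeca-3,5-dien-9-yn-1-yl]furan | C#C[C@@H](C)C/C=C/C(C)=C/CCc1coc(Cc2ccoc2)c1
F2 | step 7 | {(3S,5E,7E)-10-[5-(furan-3-ylmethyl)furan-3-yl]-3,7-dimethyldeca-5,7-dien-1-yn-1-yl}lithium | [Li]C#C[C@@H](C)C/C=C/C(C)=C/CCc1coc(Cc2ccoc2)c1
F3 | step 3 | lithium (5-lithiofuran-3-yl)(morpholin-4-yl)methanolate | [Li]c1cc(co1)C(O[Li])N1CCOCC1
F4 | step 3 | 5-(furan-3-ylmethyl)furan-3-carbaldehyde | O=Cc1coc(Cc2ccoc2)c1
F5 | step 3 | [5-(furan-3-ylmethyl)furan-3-yl]methanol | OCc1coc(Cc2ccoc2)c1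
F6 | step 3 | 4-(chloromethyl)-2-(furan-3-ylmethyl)furan | ClCc1coc(Cc2ccoc2)c1
F7 | step 3 | {[5-(furan-3-ylmethyl)furan-3-yl]methyl}magnesium chloride | Cl[Mg]Cc1coc(Cc2ccoc2)c1
F8 | step 6 | (2E)-5-[5-(furan-3-ylmethyl)furan-3-yl]-2-methylpent-2-enal | O=C/C(C)=C/CCc1coc(Cc2ccoc2)c1
F9 | step 6 | (3S)-3-methyl-5-[tri(propan-2-yl)silyl]pent-4-yn-1-ol | CC(C)[Si](C(C)C)(C(C)C)C#C[C@@H](C)CCO
F10 | step 6 | 5-{[(3S)-3-methyl-5-[tri(propan-2-yl)silyl]pent-4-yn-1-yl]sulfanyl}-1-phenyl-1H-tetrazole | CC(C)[Si](C(C)C)(C(C)C)C#C[C@@H](C)CCSc1nnnn1-c1ccccc1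
F11 | step 6 | 5-{[(3S)-3-methyl-5-[tri(propan-2-yl)silyl]pent-4-yn-1-yl]sulfonyl}-1-phenyl-1H-tetrazole | CC(C)[Si](C(C)C)(C(C)C)C#C[C@@H](C)CCS(=O)(=O)c1nnnn1-c1ccccc1
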